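**Plan**

1. Larreantin is numbered as a naphthoquinone: C1=O beside C2–OMe, aryl on C8, methyl on C7, benzyl on C6; ring A is the quinone and ring B the benzenoid ring. Since C7=C8 (with its methyl and aryl groups) sits on C8a of the methoxyquinone, C7=C8–C8a=C4a is a vinylquinone diene, and C5–C6 with the benzyl group is the carbon pair of an enol ether.
2. Retrosynthesis: the two phenols are masked as benzyl ethers and ring B is taken back to its 6-methoxy-5,6-dihydro-1,4-diol form. C4a–C5 and C6–C7 are then cut together ([4+2]), giving an (E)-6-(1-arylprop-1-enyl)-2-methoxybenzoquinone and a 3-aryl-2-methoxypropene.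
3. The quinone is cut at the C8–aryl bond (Suzuki coupling of a (Z)-enol triflate) and at the ring A–C8 bond (ortho-lithiation of MOM-protected guaiacol, then acylation). The enol ether comes from methyl homovanillate by benzylation and ester methylenation.
4. Forward: ring A is bought as guaiacol and oxidised to the quinone just before the key step. Ring B is the only ring made; it closes in the cycloaddition of step 9 and is aromatised by loss of methanol, after which oxidation and debenzylation finish the synthesis.
5. Stereochemistry: the target has no stereocentre. The one element that counts is the E geometry of the diene (methyl trans to the quinone), set by (Z)-selective enolisation/triflation and a retentive coupling. The C6 centre of the adduct is racemic and is erased on aromatisation.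

Key step: step 9

Assumption: (4-benzyloxy-3-methoxyphenyl)boronic acid, methyl homovanillate and N-methoxy-N-methylpropanamide are taken as catalogue compounds; intermediates with stereocentres are racemic because the target is achiral.

**Route**

Step 1
Reactants: 1 guaiacol (2-methoxyphenol)
Product: 2 1-methoxy-2-(methoxymethoxy)benzene
Conditions: MOMCl, i-Pr2NEt, CH2Cl2, 0 °C to rt
Reagents that add atoms: chloromethyl methyl ether (MOMCl), COCCl
Why: Williamson-type O-alkylation of the phenol by the α-chloro ether gives the MOM ether, which masks the phenol and is the stronger of the two ortho-directing groups for the next step.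

Step 2
Reactants: 2 1-methoxy-2-(methoxymethoxy)benzene; 3 N-methoxy-N-methylpropanamide
Product: 6 1-[3-methoxy-2-(methoxymethoxy)phenyl]propan-1-one, via aryllithium 4 (not isolated), via lithium hemiaminal alkoxide 5 (not isolated)
Conditions: n-BuLi, TMEDA, Et2O, 0 °C to rt; then 3, −78 to 0 °C; aq NH4Cl
Reagents that add atoms: none
Why: Directed ortho-metalation places lithium at C3 next to the chelating OMOM group (a better director than OMe), and the Weinreb ketone synthesis stops at chelate 5, so the ethyl ketone is released only on quench and no tertiary alcohol should form.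

Step 3
Reactants: 6 1-[3-methoxy-2-(methoxymethoxy)phenyl]propan-1-one
Product: 8 (Z)-1-[3-methoxy-2-(methoxymethoxy)phenyl]prop-1-en-1-yl trifluoromethanesulfonate, via potassium (Z)-enolate 7 (not isolated)
Conditions: KN(SiMe3)2, THF, −78 °C; then PhNTf2, −78 to 0 °C
Reagents that add atoms: N-phenylbis(trifluoromethanesulfonimide) (PhNTf2), O=S(=O)(N(c1ccccc1)S(=O)(=O)C(F)(F)F)C(F)(F)F
Why: Kinetic deprotonation of an aryl ethyl ketone should give the (Z)-enolate (methyl syn to oxygen, avoiding allylic strain against the aryl group), and O-sulfonylation by PhNTf2 (enol triflate formation) fixes this geometry, which is the origin of the diene geometry.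

Step 4
Reactants: 8 (Z)-1-[3-methoxy-2-(methoxymethoxy)phenyl]prop-1-en-1-yl trifluoromethanesulfonate
Product: 9 (Z)-1-(2-hydroxy-3-methoxyphenyl)prop-1-en-1-yl trifluoromethanesulfonate
Conditions: conc. HCl (cat.), MeOH, 40 °C
Reagents that add atoms: none
Why: Acid-catalysed transacetalisation (methanolysis of the MOM ether) is carried out while the only alkene is the enol triflate, which the sulfonate deactivates toward protonation, so the geometry from step 3 should not scramble and no acid ever meets the later electron-rich diarylpropene.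

Step 5
Reactants: 9 (Z)-1-(2-hydroxy-3-methoxyphenyl)prop-1-en-1-yl trifluoromethanesulfonate; 10 (4-benzyloxy-3-methoxyphenyl)boronic acid
Product: 11 (E)-2-[1-(4-benzyloxy-3-methoxyphenyl)prop-1-en-1-yl]-6-methoxyphenol
Conditions: Pd(PPh3)4 (5 mol %), K3PO4 (3 equiv), dioxane–H2O, 70 °C
Reagents that add atoms: none
Why: Suzuki–Miyaura coupling of an alkenyl triflate under zerovalent palladium catalysis proceeds with retention, so the guaiacyl ring takes the place of the triflate cis to the methyl group and the (E)-diarylpropene should result, the phenol riding along as its phenoxide and the aryl benzyl ether being inert.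

Step 6
Reactants: 11 (E)-2-[1-(4-benzyloxy-3-methoxyphenyl)prop-1-en-1-yl]-6-methoxyphenol
Product: 12 2-[(E)-1-(4-benzyloxy-3-methoxyphenyl)prop-1-en-1-yl]-6-methoxy-1,4-benzoquinone
Conditions: (KSO3)2NO (2.5 equiv), KH2PO4, acetone–H2O, 0 °C to rt; used at once
Reagents that add atoms: potassium nitrosodisulfonate, (KSO3)2NO, [K+].[K+].[O-]S(=O)(=O)N([O])S(=O)(=O)[O-]
Why: Teuber oxidation, in which the nitrosodisulfonate radical abstracts the phenolic hydrogen and a second equivalent adds at the free para position to deliver the para-quinone, while the benzyl-protected phenol and the alkene should be untouched at buffered pH.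

Step 7
Reactants: 13 methyl homovanillate (methyl 2-(4-hydroxy-3-methoxyphenyl)acetate)
Product: 14 methyl 2-(4-benzyloxy-3-methoxyphenyl)acetate
Conditions: BnBr, K2CO3, acetone, reflux
Reagents that add atoms: benzyl bromide, BrCc1ccccc1
Why: Williamson etherification of the only acidic OH group, with the methyl ester stable to K2CO3 in acetone.

Step 8
Reactants: 14 methyl 2-(4-benzyloxy-3-methoxyphenyl)acetate
Product: 15 1-benzyloxy-2-methoxy-4-(2-methoxyprop-2-en-1-yl)benzene
Conditions: Cp2TiMe2 (2.5 equiv), PhMe–THF, 65 °C, dark; filtration through basic Al2O3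
Reagents that add atoms: dimethyltitanocene, Cp2TiMe2, C[Ti](C)(C1C=CC=C1)C1C=CC=C1
Why: Petasis methylenation, in which thermolysis of Cp2TiMe2 gives Cp2Ti=CH2 that converts the ester carbonyl into the 1,1-disubstituted enol ether through an oxatitanacyclobutane, and because the reagent is non-basic it should neither enolise the arylacetate nor move the new double bond into conjugation.

Step 9
Reactants: 12 2-[(E)-1-(4-benzyloxy-3-methoxyphenyl)prop-1-en-1-yl]-6-methoxy-1,4-benzoquinone; 15 1-benzyloxy-2-methoxy-4-(2-methoxyprop-2-en-1-yl)benzene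
Product: 18 racemic 8-(4-benzyloxy-3-methoxyphenyl)-6-(4-benzyloxy-3-methoxybenzyl)-2,6-dimethoxy-7-methyl-5,6-dihydronaphthalene-1,4-diol, via primary cycloadduct 16 (not isolated), via ortho-quinone methide tautomer 17 (not isolated)
Conditions: 15 (2 equiv), PhMe, 60 °C, Ar, dark, base-washed glassware
Reagents that add atoms: none
Why: The electron-poor diene C7=C8–C8a=C4a of 12 and the electron-rich alkene of 15 should combine in an inverse-electron-demand Diels–Alder reaction that is concerted but asynchronous: the enol ether CH2 bonds first to C4a, the quinone carbon beta to the more electrophilic C1=O (C4=O is damped as a vinylogous ester by the C2 methoxy group), and the oxocarbenium-like C6 is then captured by C7 of the styrene-type alkene. The closest known reaction type is the cycloaddition of vinylquinones as 4π components with enol ethers and other donor alkenes, followed by tautomerisation of the isoquinone methide adducts to hydroquinones. Ring B is closed as the six-membered ring of an intermolecular [4+2] cycloaddition, the second bond corresponding in the stepwise limit to a 6-endo cation–olefin closure onto C7. Adduct 16 should regain the aromaticity of ring A by enolisation of C4=O through H-4a to give ortho-quinone methide 17, followed by a 1,5-hydrogen shift from C7 to O1, which leaves C7=C8 in place and a tertiary methyl ether at C6. The quaternary C6 is the only stereocentre left in 18; it forms without control as a racemate (the cis H-4a/H-7 relation in 16 follows from suprafacial addition) and is deleted in step 10, so no facial or endo/exo selectivity is needed. What the step does need is regio- and periselectivity, secured by the C1=O activation of C4a, by the methoxy group that deactivates C2=C3 as a competing dienophile, and by the E geometry of 12, which puts hydrogen and not methyl on the inside of the s-cis diene.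

Step 10
Reactants: 18 racemic 8-(4-benzyloxy-3-methoxyphenyl)-6-(4-benzyloxy-3-methoxybenzyl)-2,6-dimethoxy-7-methyl-5,6-dihydronaphthalene-1,4-diol
Product: 20 8-(4-benzyloxy-3-methoxyphenyl)-6-(4-benzyloxy-3-methoxybenzyl)-2-methoxy-7-methylnaphthalene-1,4-dione, via naphthohydroquinone 19 (not isolated)
Conditions: p-TsOH·H2O (cat.), CH2Cl2, rt; then Ag2O, MgSO4, rt
Reagents that add atoms: none
Why: Protonation should ionise the tertiary allylic C6–OMe bond to a cation delocalised onto the doubly benzylic C8, and loss of H-5 aromatises ring B (E1 elimination of methanol), after which Ag2O dehydrogenates the naphthohydroquinone to the quinone without affecting benzyl or methyl ethers.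

Step 11
Reactants: 20 8-(4-benzyloxy-3-methoxyphenyl)-6-(4-benzyloxy-3-methoxybenzyl)-2-methoxy-7-methylnaphthalene-1,4-dione
Product: 21 larreantin, 8-(4-hydroxy-3-methoxyphenyl)-6-(4-hydroxy-3-methoxybenzyl)-2-methoxy-7-methylnaphthalene-1,4-dione
Conditions: BCl3, C6Me5H, CH2Cl2, −78 °C; then H2O
Reagents that add atoms: none
Why: Lewis acid-mediated debenzylation, in which BCl3 with pentamethylbenzene as a non-Lewis-basic benzyl cation scavenger cleaves aryl benzyl ethers at −78 °C, a temperature at which the aryl and quinone methyl ethers are expected to persist.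

**Compound list**

1 | guaiacol (2-methoxyphenol) | COc1ccccc1O | starting material
2 | 1-methoxy-2-(methoxymethoxy)benzene | COCOc1ccccc1OC | intermediate
3 | N-methoxy-N-methylpropanamide | CCC(=O)N(C)OC | starting material
4 | [3-methoxy-2-(methoxymethoxy)phenyl]lithium | [Li]c1cccc(OC)c1OCOC | intermediate (not isolated)
5 | lithium 1-[methoxy(methyl)amino]-1-[3-methoxy-2-(methoxymethoxy)phenyl]propan-1-olate | CCC([O-])(N(C)OC)c1cccc(OC)c1OCOC.[Li+] | intermediate (not isolated)
6 | 1-[3-methoxy-2-(methoxymethoxy)phenyl]propan-1-one | CCC(=O)c1cccc(OC)c1OCOC | intermediate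
7 | potassium (Z)-1-[3-methoxy-2-(methoxymethoxy)phenyl]prop-1-en-1-olate | C/C=C(\[O-])c1cccc(OC)c1OCOC.[K+] | intermediate (not isolated)
8 | (Z)-1-[3-methoxy-2-(methoxymethoxy)phenyl]prop-1-en-1-yl trifluoromethanesulfonate | C/C=C(\OS(=O)(=O)C(F)(F)F)c1cccc(OC)c1OCOC | intermediate
9 | (Z)-1-(2-hydroxy-3-methoxyphenyl)prop-1-en-1-yl trifluoromethanesulfonate | C/C=C(\OS(=O)(=O)C(F)(F)F)c1cccc(OC)c1O | intermediate
10 | (4-benzyloxy-3-methoxyphenyl)boronic acid | OB(O)c1ccc(OCc2ccccc2)c(OC)c1 | starting material
11 | (E)-2-[1-(4-benzyloxy-3-methoxyphenyl)prop-1-en-1-yl]-6-methoxyphenol | C/C=C(\c1ccc(OCc2ccccc2)c(OC)c1)c1cccc(OC)c1O | intermediate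
12 | 2-[(E)-1-(4-benzyloxy-3-methoxyphenyl)prop-1-en-1-yl]-6-methoxy-1,4-benzoquinone | C/C=C(\c1ccc(OCc2ccccc2)c(OC)c1)C1=CC(=O)C=C(OC)C1=O | intermediate
13 | methyl homovanillate | COC(=O)Cc1ccc(O)c(OC)c1 | starting material
14 | methyl 2-(4-benzyloxy-3-methoxyphenyl)acetate | COC(=O)Cc1ccc(OCc2ccccc2)c(OC)c1 | intermediate
15 | 1-benzyloxy-2-methoxy-4-(2-methoxyprop-2-en-1-yl)benzene | C=C(OC)Cc1ccc(OCc2ccccc2)c(OC)c1 | intermediate
16 | 8-(4-benzyloxy-3-methoxyphenyl)-6-(4-benzyloxy-3-methoxybenzyl)-2,6-dimethoxy-7-methyl-4a,5,6,7-tetrahydronaphthalene-1,4-dione; H-4a and H-7 cis, both C6 epimers, racemic | COC1=CC(=O)[C@@H]2CC(OC)(Cc3ccc(OCc4ccccc4)c(OC)c3)[C@H](C)C(c3ccc(OCc4ccccc4)c(OC)c3)=C2C1=O | intermediate (not isolated)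
17 | 8-(4-benzyloxy-3-methoxyphenyl)-6-(4-benzyloxy-3-methoxybenzyl)-4-hydroxy-2,6-dimethoxy-7-methyl-6,7-dihydronaphthalen-1(5H)-one; diastereomer mixture, racemic | COC1=CC(O)=C2CC(OC)(Cc3ccc(OCc4ccccc4)c(OC)c3)C(C)C(c3ccc(OCc4ccccc4)c(OC)c3)=C2C1=O | intermediate (not isolated)
18 | 8-(4-benzyloxy-3-methoxyphenyl)-6-(4-benzyloxy-3-methoxybenzyl)-2,6-dimethoxy-7-methyl-5,6-dihydronaphthalene-1,4-diol; racemic | COc1cc(O)c2c(c1O)C(c1ccc(OCc3ccccc3)c(OC)c1)=C(C)C(OC)(Cc1ccc(OCc3ccccc3)c(OC)c1)C2 | intermediate
19 | 8-(4-benzyloxy-3-methoxyphenyl)-6-(4-benzyloxy-3-methoxybenzyl)-2-methoxy-7-methylnaphthalene-1,4-diol | COc1cc(O)c2cc(Cc3ccc(OCc4ccccc4)c(OC)c3)c(C)c(-c3ccc(OCc4ccccc4)c(OC)c3)c2c1O | intermediate (not isolated)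
20 | 8-(4-benzyloxy-3-methoxyphenyl)-6-(4-benzyloxy-3-methoxybenzyl)-2-methoxy-7-methylnaphthalene-1,4-dione | COC1=CC(=O)c2cc(Cc3ccc(OCc4ccccc4)c(OC)c3)c(C)c(-c3ccc(OCc4ccccc4)c(OC)c3)c2C1=O | intermediate
21 | larreantin | COC1=CC(=O)c2cc(Cc3ccc(O)c(OC)c3)c(C)c(-c3ccc(O)c(OC)c3)c2C1=O | target

**Totals and risks**

Total step count: 11. Longest linear sequence: 9 steps (steps 1–6 and 9–11, from guaiacol).

Steps most likely to fail:

Step 9. The vinylquinone may dimerise (one molecule as diene, a second as dienophile) faster than it is trapped. The enol ether may be hydrolysed or isomerised to the conjugated styrenyl ether by adventitious acid. Redox exchange between the hydroquinone product and unreacted quinone may also drain the diene. The fallback keeps the same cycloaddition but never lets the quinone accumulate. Setting out from 12, reduction with aqueous Na2S2O4 in EtOAc should give the storable (E)-2-[1-(4-benzyloxy-3-methoxyphenyl)prop-1-en-1-yl]-6-methoxybenzene-1,4-diol F1. This is added slowly to Ag2O and an excess of 15 in PhMe over K2CO3, so that 12 is formed at low standing concentration and intercepted. The adduct is oxidised in the same flask to 8-(4-benzyloxy-3-methoxyphenyl)-6-(4-benzyloxy-3-methoxybenzyl)-2,6-dimethoxy-7-methyl-5,6-dihydronaphthalene-1,4-dione F2. Catalytic p-TsOH should then eliminate methanol, and the sequence rejoins the route at 20.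

Step 11. BCl3 may complex the quinone and, through chelation between C1=O and the C2 methoxy group, cleave that vinylogous ester along with the benzyl ethers. The fallback is reductive. Setting out from 20, hydrogenolysis (H2, Pd/C, EtOAc–MeOH, rt) should reduce the quinone and remove both benzyl groups to give 8-(4-hydroxy-3-methoxyphenyl)-6-(4-hydroxy-3-methoxybenzyl)-2-methoxy-7-methylnaphthalene-1,4-diol F3. Stirring the filtered solution in air should reoxidise only the naphthohydroquinone and deliver 21.

Step 5. Oxidative addition and transmetalation may be slow at the hindered, phenoxide-bearing enol triflate, allowing S–O cleavage back to the ketone and protodeboronation to compete. The fallback changes the order of events. Setting out from 8, the same coupling with 10 on the MOM-protected triflate should give (E)-1-[1-(4-benzyloxy-3-methoxyphenyl)prop-1-en-1-yl]-3-methoxy-2-(methoxymethoxy)benzene F4. The acetal is then removed without protic acid (ZnBr2, n-PrSH, CH2Cl2, 0 °C), so that the diarylpropene geometry is not put at risk by protonation, and the sequence rejoins the route at 11.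

**Further compounds**

F1 | step 9 | (E)-2-[1-(4-benzyloxy-3-methoxyphenyl)prop-1-en-1-yl]-6-methoxybenzene-1,4-diol | C/C=C(\c1ccc(OCc2ccccc2)c(OC)c1)c1cc(O)cc(OC)c1O
F2 | step 9 | 8-(4-benzyloxy-3-methoxyphenyl)-6-(4-benzyloxy-3-methoxybenzyl)-2,6-dimethoxy-7-methyl-5,6-dihydronaphthalene-1,4-dione, racemic | COC1=CC(=O)C2=C(C1=O)C(c1ccc(OCc3ccccc3)c(OC)c1)=C(C)C(OC)(Cc1ccc(OCc3ccccc3)c(OC)c1)C2
F3 | step 11 | 8-(4-hydroxy-3-methoxyphenyl)-6-(4-hydroxy-3-methoxybenzyl)-2-methoxy-7-methylnaphthalene-1,4-diol | COc1cc(O)c2cc(Cc3ccc(O)c(OC)c3)c(C)c(-c3ccc(O)c(OC)c3)c2c1O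
F4 | step 5 | (E)-1-[1-(4-benzyloxy-3-methoxyphenyl)prop-1-en-1-yl]-3-methoxy-2-(methoxymethoxy)benzene | C/C=C(\c1ccc(OCc2ccccc2)c(OC)c1)c1cccc(OC)c1OCOC
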